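**Retrosynthesis**
- Target 18 ← esterification and oxidation of the CH2OH of 16, which is carried as a TBS ether through the route ← diimide reduction of the ring C=C of dihydrodioxine 14.
- Key step: 14 is formed by suprafacial [4+2] photooxygenation (singlet O2) of the (E,E)-diene 13. The only ring formed in the route is the 1,2-dioxane (as the dihydrodioxine).
- Diene 13 ← Julia–Kocienski olefination of a Roche-derived PT-sulfone (6) with the (E)-keto-enal 12.
- Enal 12 ← HWE, DIBAL and MnO2 from dihydro-β-ionone (7), then ozonolysis of its cyclohexene ring, which unmasks the hindered 1,6-diketone chain.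

Assumptions: (R)-3-bromo-2-methylpropan-1-ol (1) and dihydro-β-ionone (7) are commercial. The E/Z mixtures from the HWE (step 4) and the dioxine diastereomers (step 9) are separable by chromatography.

---

**Step 1**
Reactants: 1 (R)-3-bromo-2-methylpropan-1-ol; 2 TBSCl
Product: 3 tert-butyl{[(2R)-3-bromo-2-methylpropyl]oxy}dimethylsilane
Conditions: TBSCl, imidazole, DMF, 0 °C → rt
Reagents that add atoms: TBSCl, CC(C)(C)[Si](C)(C)Cl
Why: Standard silylation of the primary alcohol; the stereocenter is not involved. This Roche-derived center becomes the propanoate CH(Me) of the target.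

**Step 2**
Reactants: 3; 4 1-phenyl-1H-tetrazole-5-thiol
Product: 5 (R)-5-{[3-(TBSO)-2-methylpropyl]thio}-1-phenyl-1H-tetrazole
Conditions: 4, K2CO3, DMF, 50 °C
Reagents that add atoms: 1-phenyltetrazole-5-thiol, Sc1nnnn1-c1ccccc1
Why: SN2 displacement at the primary bromide by the thiolate; the β-stereocenter is untouched and there is no acidifying group that could racemize it.

**Step 3**
Reactants: 5
Product: 6 (R)-5-{[3-(TBSO)-2-methylpropyl]sulfonyl}-1-phenyl-1H-tetrazole
Conditions: (NH4)6Mo7O24 (cat.), 30% H2O2, EtOH, 0 °C → rt
Reagents that add atoms: hydrogen peroxide, OO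
Why: Mo-catalysed sulfide-to-sulfone oxidation under neutral conditions, so the silyl ether survives; this gives the Julia–Kocienski donor.

**Step 4**
Reactants: 7 dihydro-β-ionone; 8 triethyl phosphonoacetate
Product: 9 ethyl (2E)-3-methyl-5-(2,6,6-trimethylcyclohex-1-en-1-yl)pent-2-enoate
Conditions: 8, NaH, THF, 0 °C → 50 °C; separate E from Z (E:Z about 3:1)
Reagents that add atoms: triethyl phosphonoacetate, CCOC(=O)CP(=O)(OCC)OCC
Why: Horner–Wadsworth–Emmons olefination of the only ketone present. The thermodynamic E-enoate has the chain trans to the ester, which fixes the C5=C6 geometry needed for cis-3,6 stereochemistry later.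

**Step 5**
Reactants: 9
Product: 10 (2E)-3-methyl-5-(2,6,6-trimethylcyclohex-1-en-1-yl)pent-2-en-1-ol
Conditions: DIBAL-H, CH2Cl2, −78 → 0 °C
Reagents that add atoms: none
Why: DIBAL reduces the ester 1,2 to the allylic alcohol; the tetrasubstituted ring alkene and the E-alkene are untouched (no ketone is present yet).

**Step 6**
Reactants: 10
Product: 11 (2E)-3-methyl-5-(2,6,6-trimethylcyclohex-1-en-1-yl)pent-2-enal
Conditions: MnO2, CH2Cl2, rt
Reagents that add atoms: none
Why: MnO2 oxidizes the allylic alcohol selectively with retention of alkene geometry.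

**Step 7**
Reactants: 11
Product: 12 (2E)-3,7,7-trimethyl-6,11-dioxododec-2-enal
Conditions: O3, CH2Cl2/MeOH, −78 °C (about 1 equiv); then Me2S, −78 °C → rt
Reagents that add atoms: ozone, [O-][O+]=O
Why: Ozonolysis cleaves the electron-rich tetrasubstituted ring alkene, which is much more reactive than the electron-poor enal alkene. This gives the 2,2-dimethyl-1,6-diketone chain of the target with the E-enal intact.

**Step 8**
Reactants: 6; 12
Product: 13 (10E,12E,14S)-15-(TBSO)-6,6,10,14-tetramethylpentadeca-10,12-diene-2,7-dione
Conditions: 6 (1.3 equiv), KHMDS (1.25 equiv), DME, −60 °C; add 12; −60 °C → rt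
Reagents that add atoms: none
Why: Julia–Kocienski olefination of the PT-sulfone anion with the enal gives the E-C3=C4 bond. The enal keeps the R2 chain trans to C4, which sets up the required cis-3,6 relationship. Using no excess base avoids ketone enolization, and the Roche-derived center is not epimerizable here.

**Step 9 (key step)**
Reactants: 13
Product: 14 3,6-dihydro-1,2-dioxine (Ca R, C3 S, C6 S by CIP), the desired diastereomer
Conditions: O2, TPP (cat.), hν (visible), CH2Cl2, −20 → 0 °C; chromatographic separation of the two diastereomers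
Reagents that add atoms: oxygen, O=O
Why: [4+2] cycloaddition of singlet O2 is suprafacial, so the outside substituents at C3 and C6 (the propanoate precursor and the chain) end up cis while the inside Me and H end up on the same face, giving the (3S,6R)-type arrangement. The remote Ca center biases the face; the dr is modest and the minor diastereomer is removed by chromatography.

**Step 10**
Reactants: 14
Product: 15 saturated 1,2-dioxane TBS ether (Ca R, C3 S, C6 R by CIP)
Conditions: KO2C–N=N–CO2K, AcOH, MeOH/CH2Cl2, 0 °C → rt
Reagents that add atoms: none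
Why: Diimide reduces the unhindered cis-disubstituted C=C by syn H2 transfer without cleaving the O–O bond. The three ketones are untouched (a hydrazine-free diimide source avoids hydrazone formation). No stereocenter is altered.

**Step 11**
Reactants: 15
Product: 16 primary alcohol (Ca R, C3 S, C6 R by CIP)
Conditions: HF·pyridine, pyridine, THF, 0 °C → rt
Reagents that add atoms: none
Why: Buffered fluoride desilylation under mild conditions that the tertiary dialkyl peroxide and the ketones tolerate.

**Step 12**
Reactants: 16
Product: 17 (2S)-2-[(3S,6R)-6-(4,4-dimethyl-3,8-dioxononyl)-6-methyl-1,2-dioxan-3-yl]propanoic acid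
Conditions: TEMPO (cat.), PhI(OAc)2 (2.5 equiv), MeCN/H2O 1:1, rt
Reagents that add atoms: water, O
Why: TEMPO/BAIB oxidation (Epp–Widlanski) takes the primary alcohol through its hydrate to the acid under mildly acidic conditions. These conditions do not enolize the α-center or eliminate the β-peroxide, and the peroxide and ketones survive.

**Step 13**
Reactants: 17
Product: 18 target, methyl (2S)-2-[(3S,6R)-6-(4,4-dimethyl-3,8-dioxononyl)-6-methyl-1,2-dioxan-3-yl]propanoate (Diacarperoxide B)
Conditions: TMSCHN2, MeOH/PhH, 0 °C
Reagents that add atoms: trimethylsilyldiazomethane, C[Si](C)(C)C=[N+]=[N-]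
Why: Neutral methylation of the carboxylic acid does not racemize the α-center or open the β-peroxy ester.

---

**Compound list**

| # | Name | SMILES | Role |
|---|---|---|---|
| 1 | (R)-3-bromo-2-methylpropan-1-ol | OC[C@@H](C)CBr | starting material |
| 2 | tert-butyldimethylsilyl chloride | CC(C)(C)[Si](C)(C)Cl | starting material |
| 3 | (R)-TBS 3-bromo-2-methylpropyl ether | CC(C)(C)[Si](C)(C)OC[C@@H](C)CBr | intermediate |
| 4 | 1-phenyl-1H-tetrazole-5-thiol | Sc1nnnn1-c1ccccc1 | starting material |
| 5 | PT-sulfide | CC(C)(C)[Si](C)(C)OC[C@@H](C)CSc1nnnn1-c1ccccc1 | intermediate |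
| 6 | PT-sulfone | CC(C)(C)[Si](C)(C)OC[C@@H](C)CS(=O)(=O)c1nnnn1-c1ccccc1 | intermediate |
| 7 | dihydro-β-ionone | CC(=O)CCC1=C(C)CCCC1(C)C | starting material |
| 8 | triethyl phosphonoacetate | CCOC(=O)CP(=O)(OCC)OCC | starting material |
| 9 | ethyl (E)-enoate | CCOC(=O)/C=C(\C)CCC1=C(C)CCCC1(C)C | intermediate |
| 10 | (E)-allylic alcohol | OC/C=C(\C)CCC1=C(C)CCCC1(C)C | intermediate |
| 11 | (E)-enal | O=C/C=C(\C)CCC1=C(C)CCCC1(C)C | intermediate |
| 12 | (E)-keto-enal | O=C/C=C(\C)CCC(=O)C(C)(C)CCCC(C)=O | intermediate |
| 13 | (E,E)-diene | CC(C)(C)[Si](C)(C)OC[C@@H](C)/C=C/C=C(\C)CCC(=O)C(C)(C)CCCC(C)=O | intermediate |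
| 14 | dihydrodioxine | CC(C)(C)[Si](C)(C)OC[C@@H](C)[C@@H]1C=C[C@](C)(CCC(=O)C(C)(C)CCCC(C)=O)OO1 | intermediate |
| 15 | 1,2-dioxane TBS ether | CC(C)(C)[Si](C)(C)OC[C@@H](C)[C@@H]1CC[C@](C)(CCC(=O)C(C)(C)CCCC(C)=O)OO1 | intermediate |
| 16 | primary alcohol | OC[C@@H](C)[C@@H]1CC[C@](C)(CCC(=O)C(C)(C)CCCC(C)=O)OO1 | intermediate |
| 17 | carboxylic acid | OC(=O)[C@@H](C)[C@@H]1CC[C@](C)(CCC(=O)C(C)(C)CCCC(C)=O)OO1 | intermediate |
| 18 | Diacarperoxide B | COC(=O)[C@@H](C)[C@@H]1CC[C@](C)(CCC(=O)C(C)(C)CCCC(C)=O)OO1 | target |

---

**Totals**
- Total steps: 13.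
- Longest linear sequence: 10 steps (7 → 9 → 10 → 11 → 12 → 13 → 14 → 15 → 16 → 17 → 18, counting steps 4–13).

**Three steps most likely to fail**
1. **Step 9, photooxygenation.**
   - The diene has a Z-type methyl on the inside of the s-cis conformer, and the trisubstituted terminus invites the competing ene reaction. The diastereoselectivity from the remote Ca center is also modest.
   - Fallback: build the ring by intramolecular SN2 of a tertiary hydroperoxide (from the tertiary alcohol with H2O2/acid) on a C3 secondary mesylate, or by hydroperoxide oxa-Michael addition, and set C3 by substrate control from the Roche fragment.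
2. **Step 8, Julia–Kocienski with a tri-carbonyl enal.**
   - Ketone enolization or addition, or E/Z leakage, could lower the yield.
   - Fallback: couple an (E)-vinylboronate made from the Roche fragment (alkyne from its aldehyde, then hydroboration) with an (E)-vinyl iodide of the keto chain by Suzuki coupling under mild Pd conditions.
3. **Step 7, chemoselective ozonolysis.**
   - Over-oxidation of the enal or aldehyde, or incomplete reduction of the ketone ozonide, could occur.
   - Fallback: skip the ring cleavage and assemble the chain by acylation. A Weinreb amide of 2,2-dimethyl-6-oxoheptanoic acid (the methyl ketone protected as its ketal) would be treated with an organozinc reagent from the (E)-bromo-enoate, followed by ketal removal.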